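The runs were computed for an exercise; the scatter is artificial.

Q comes slowly in the earlier runs: this flask's Q may still be rising at 50 min, and neither run was read at that time.

| flask | E | remark | time |
|---|---|---|---|
| summer | 28 mM | run made earlier |  |
| spring | 44 mM | run made earlier |  |
| flask | 20 mM |  | 50 min |

- summer (time / min: Q / %): 12.0: 18.8; 15.0: 23.3; 25.0: 29.2; 30.0: 26.8; 40.0: 32.5; 60.0: 34.4
- spring (time / min: Q / %): 12.0: 17.6; 15.0: 20.8; 25.0: 25.4; 30.0: 28.4; 40.0: 30.1; 60.0: 29.2

(standard deviation of a reading: 1 percentage point)

1. when, up to 50 min, the flask holds most Q
2. the amount of Q, in percent of the E charged, at that time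



I replace each curve at 50 min by the mean of its readings at 40.0 min and 60.0 min: 33.5 % of the charge in summer and 29.6 % in spring, where the heavier charge keeps less. That gives 0.0239 /mM: this is the charge penalty, the rise in the reciprocal of the share of Q per mM charged. Taken down from the summer charge to this flask's 20 mM, it gives 35.7 %.

The weak link is the mean, since a curve bending over lies above its chord. The summer reading of 18.8 % at 12.0 min gives a time constant of 14.5 min for the approach to the level. With that constant the curve at 50 min stands above the chord by a factor of 1.01, which is 0.29 percentage points on this flask's share. So I commit to 36.0 % for this flask at 50 min. The spring fall between those two readings, 0.9 points, is less than the scatter of 1 point in one reading.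

The forecast says 37 % at 48 min, which is 1.00 point above my share, and it reads the runs as “a competing loss, higher order in E, takes more at higher concentration”.

The flask gives 36.8 % at 50.0 min, and the forecast holds.

    E ⇌ Q (K = 1.31, k = 3.80 × 10⁻⁴ /s)
    E ⇌ Z (K = 17.0, k = 4.30 × 10⁻⁶ /s)
    2 E → G (k = 0.00818 /M/s)

At 50.0 min this flask's E goes into Q at 3.6 times the rate at which it goes into G, counting the forward rate of the reversible step alone; this is the selectivity factor. By their own step alone, both ways together, E and Q relax with a half-life of 17.2 min, shorter than the 50 min allowed, and at that limit this flask holds 32.3 % E beside 36.8 % Q. For a flask like this one with 34 mM of E, the penalty and the same chord factor give 32.2 %; the computed result is 31.8 %.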